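The constants of this flask say how long a catalyst molecule waits at each station of its round, so I began from them.

    substrate + free catalyst → catalyst intermediate A (k1 = 130 /M/h)
    2 free catalyst ⇌ resting dimer, settled at all times (K2 = 33 /M)
    catalyst intermediate C ⇌ free catalyst + product (K3 = 1.9 M, k3 = 5.1 /h)
    reagent + catalyst intermediate B → catalyst intermediate C (k4 = 25 /M/h)
    catalyst intermediate A ⇌ catalyst intermediate B (K5 = 0.84, k5 = 6.2 /h)

substrate 0.28 M; reagent 1.00 equiv (fed, over 10 h); free catalyst 4.4 mol%; time 20 h

* part of the substrate gone at 20 h
* the product standing at 20 h, as a percentage of the substrate charged

I followed one catalyst molecule round the cycle and dropped the resting dimer and the way back of step 3. In a steady round, each form holds catalyst in proportion to its wait. Free catalyst waits for substrate, catalyst intermediate A waits for step 5, and catalyst intermediate C waits for step 3. With c(substrate) at half its charge, these waits sum to 0.412 h. Catalyst intermediate B waits for reagent, and intermediate A stands beside it through the balance of step 5. With c(reagent) at half its charge, that adds 0.626 h, a longer wait than the others together.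

The sum of these waits is the turn time 1.04 h, the time of one full round. The 0.0123 M of catalyst then turns over 0.0118 M/h, less than the feed of 0.0280 M/h, so I expected reagent to pile up.

I froze the turn time and treated reagent as lost at a pseudo-first-order constant, turnover divided by c(reagent). Real c(reagent) lies between the outer rows, so I expected the flask between them too, as an estimate and not a bound.

| c(reagent) frozen at | constant | reagent left |
|---|---|---|
| near nothing | 0.141 /h | 13.2% |
| half its charge | 0.0848 /h | 28.9% |
| its whole charge | 0.0607 /h | 40.9% |

I committed to the middle row. Adding the substrate held in intermediates A and B to the reagent used gave an estimated conversion of 74.4%. Subtracting the reagent held in intermediate C from the reagent used gave an estimated yield of 70.3%.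

The forecast gave 77% and 73%, holding that “The cycle cannot keep up”.

The flask gave 75.6% and 71.5%, with 28% of its reagent left at 20.0 h. With substrate and reagent frozen at half their charges, my turn time put 18.9% of the catalyst in intermediate C; the flask had 22.6% at 10.0 h and 13.1% at 20.0 h. The neighbouring flask had 0.11 M of substrate, with the same equivalents and loading. Its turn time came to 2.09 h, and its constant to 0.0421 /h. The middle-row reckoning then gave 53.6% of its reagent left. That neighbouring flask left 55%, at conversion 48.7%.

The constants used here were chosen freely; the flask was simulated.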